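**Strategy**

Labdane numbering is used. Ring B is cut at C5–C6 and C7–C8, so that its unfunctionalised C6H2–C7H2 bridge comes from vinyltriphenylphosphonium bromide. The precursor is a 1,3-diketone: the ring A ketone (C5, between the C4 gem-dimethyl carbon and quaternary C10) carrying a propanoyl group (C9, C8 and the C8 methyl) on C10. Its only enolisable carbon, C8, adds to the vinyl salt and the ylide so formed at C6 closes ring B on the C5 carbonyl in the same flask. The C9 ketone then becomes the C8=C9 alkene through an enol triflate that receives the side chain; C10 stems from an asymmetric allylation and C14 from a glyceric ester.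

Key step: step 7

Remark: the (S)-t-BuPHOX ligand is taken to give the (S)-ketone 4, as it does with 2-methylcyclohexanone; if the sense were opposite, the (R)-ligand would be used.

**Route**

Step 1
Reactants: 1 2,2,6-trimethylcyclohexan-1-one
Product: 3 allyl 2,6,6-trimethylcyclohex-1-en-1-yl carbonate, via lithium enolate 2 (not isolated)
Conditions: LiN(SiMe3)2, THF, 0 °C; then allyl chloroformate, −78 °C
Reagents that add atoms: allyl chloroformate, C=CCOC(Cl)=O
Why: Only one α-carbon of 1 bears hydrogen, so a single tetrasubstituted enolate forms, and the hard chloroformate should trap it on oxygen (enolate O-acylation).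

Step 2
Reactants: 3 allyl 2,6,6-trimethylcyclohex-1-en-1-yl carbonate
Product: 4 (S)-2-allyl-2,6,6-trimethylcyclohexan-1-one
Conditions: Pd2(dba)3 (2.5 mol %), (S)-t-BuPHOX (6.25 mol %), THF, 25 °C
Reagents that add atoms: none
Why: Decarboxylative asymmetric allylic alkylation (Tsuji allylation): zerovalent palladium ionises the carbonate, CO2 is lost, and the enolate and allyl fragment recombine in the pocket of the ligand (S)-4-tert-butyl-2-(2-diphenylphosphinophenyl)-4,5-dihydrooxazole, which sets quaternary C10.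

Step 3
Reactants: 4 (S)-2-allyl-2,6,6-trimethylcyclohexan-1-one
Product: 5 (S)-2,2,6-trimethyl-6-[(E)-prop-1-en-1-yl]cyclohexan-1-one
Conditions: RuHCl(CO)(PPh3)3 (5 mol %), toluene, 110 °C
Reagents that add atoms: none
Why: Ruthenium hydride olefin isomerisation (hydrometalation and β-hydride elimination) should move the alkene by one position and stop there because C10 is quaternary; any (Z)-isomer is cleaved to the same aldehyde in step 4.

Step 4
Reactants: 5 (S)-2,2,6-trimethyl-6-[(E)-prop-1-en-1-yl]cyclohexan-1-one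
Product: 7 (S)-1,3,3-trimethyl-2-oxocyclohexane-1-carbaldehyde, via ozonide 6 (not isolated)
Conditions: O3, CH2Cl2, −78 °C; then Me2S, −78 °C to rt
Reagents that add atoms: ozone, [O-][O+]=O
Why: Ozonolysis with reductive work-up cleaves the propenyl double bond and leaves C9 as an aldehyde on the quaternary centre, which cannot epimerise.

Step 5
Reactants: 7 (S)-1,3,3-trimethyl-2-oxocyclohexane-1-carbaldehyde
Product: 8 (6S)-6-(1-hydroxypropyl)-2,2,6-trimethylcyclohexan-1-one (both carbinol epimers)
Conditions: EtMgBr, THF, −78 °C; aq NH4Cl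
Reagents that add atoms: ethylmagnesium bromide, CC[Mg]Br
Why: Grignard addition should be selective for the aldehyde over the ketone flanked by two quaternary carbons; the new carbinol centre is oxidised away in step 6.

Step 6
Reactants: 8 (6S)-6-(1-hydroxypropyl)-2,2,6-trimethylcyclohexan-1-one
Product: 9 (S)-2,2,6-trimethyl-6-propanoylcyclohexan-1-one
Conditions: Dess–Martin periodinane, CH2Cl2, rt
Reagents that add atoms: none
Why: Dess–Martin oxidation is non-basic, so the β-hydroxy ketone should be oxidised to the 1,3-diketone without retro-aldol cleavage.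

Step 7
Reactants: 9 (S)-2,2,6-trimethyl-6-propanoylcyclohexan-1-one
Product: 12 (8aR)-2,5,5,8a-tetramethyl-3,5,6,7,8,8a-hexahydronaphthalen-1(2H)-one (both C8 epimers), via lithium enolate 10 (not isolated), via phosphonium ylide 11 (not isolated)
Conditions: LiN(SiMe3)2, THF, −78 °C; vinyltriphenylphosphonium bromide, −78 °C to rt; then toluene, 110 °C
Reagents that add atoms: vinyltriphenylphosphonium bromide, C=C[P+](c1ccccc1)(c1ccccc1)c1ccccc1.[Br-]
Why: LiN(SiMe3)2 removes a proton from C8, the only enolisable position of 9 (C10 is quaternary and the ring A ketone has no α-hydrogen), and the enolate adds through carbon to the β-carbon of the vinylphosphonium salt (Michael addition, C7–C8), which leaves a non-stabilised ylide at C6; on heating this ylide attacks the C5 carbonyl and the oxaphosphetane collapses to the C5=C6 alkene and Ph3PO (intramolecular Wittig reaction, C5–C6). The closest known reaction type is the vinylphosphonium (Schweizer) cycloalkene annulation, in which a carbonyl-bearing carbanion and the vinyl salt give a ring by Michael addition and Wittig closure. Ring B is the only ring closed, as a six-membered ring by 6-exo-trig attack of the C6 ylide carbon on the C5 carbonyl. No lasting stereocentre is made: C10 is carried over from step 2, C8 arises as a mixture of epimers that is erased in step 9, and C5 is set in step 8. The step needs carbon rather than oxygen alkylation of the enolate and closure on C5 rather than C9; the lithium counter-ion and the soft acceptor favour carbon attack, closure on C9 would need a four-membered ring, and the reluctance of the doubly neopentyl C5 carbonyl is met by the intramolecular setting and by heating.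

Step 8
Reactants: 12 (8aR)-2,5,5,8a-tetramethyl-3,5,6,7,8,8a-hexahydronaphthalen-1(2H)-one
Product: 13 (4aR,8aR)-2,5,5,8a-tetramethyloctahydronaphthalen-1(2H)-one (both C8 epimers)
Conditions: H2 (3 atm), 10% Pd/C, EtOH, rt
Reagents that add atoms: none
Why: Catalytic hydrogenation should deliver hydrogen to the C5=C6 alkene from the face opposite the axial C10 methyl group, which gives the trans ring fusion (H-5 anti to the C10 methyl).

Step 9
Reactants: 13 (4aR,8aR)-2,5,5,8a-tetramethyloctahydronaphthalen-1(2H)-one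
Product: 15 (4aR,8aR)-2,5,5,8a-tetramethyl-3,4,4a,5,6,7,8,8a-octahydronaphthalen-1-yl trifluoromethanesulfonate, via potassium enolate 14 (not isolated)
Conditions: KN(SiMe3)2, THF, −78 to 0 °C; then PhNTf2, −78 °C to rt; aq NH4Cl
Reagents that add atoms: N-phenylbis(trifluoromethanesulfonimide), O=S(=O)(N(c1ccccc1)S(=O)(=O)C(F)(F)F)C(F)(F)F
Why: C10 is quaternary, so the ketone can enolise only toward C8; O-triflation of that enolate fixes the tetrasubstituted C8=C9 double bond regiospecifically and removes the C8 stereocentre.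

Step 10
Reactants: 15 (4aR,8aR)-2,5,5,8a-tetramethyl-3,4,4a,5,6,7,8,8a-octahydronaphthalen-1-yl trifluoromethanesulfonate
Product: 16 (4aR,8aR)-1-ethenyl-2,5,5,8a-tetramethyl-3,4,4a,5,6,7,8,8a-octahydronaphthalene
Conditions: tributyl(vinyl)stannane, Pd(PPh3)4 (5 mol %), LiCl, THF, 65 °C
Reagents that add atoms: tributyl(vinyl)stannane, C=C[Sn](CCCC)(CCCC)CCCC
Why: Stille coupling of a hindered cyclohexenyl triflate with a vinylstannane in the presence of LiCl is well suited to this substitution pattern and installs C11=C12 on C9.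

Step 11
Reactants: 17 methyl (R)-2,2-dimethyl-1,3-dioxolane-4-carboxylate
Product: 19 (R)-1-(2,2-dimethyl-1,3-dioxolan-4-yl)ethan-1-one, via Weinreb amide 18 (not isolated)
Conditions: MeNH(OMe)·HCl, i-PrMgCl, THF, −20 °C; then MeMgBr, −20 to 0 °C; aq NH4Cl
Reagents that add atoms: methylmagnesium bromide, C[Mg]Br
Why: The magnesium amide of N,O-dimethylhydroxylamine converts the ester into the Weinreb amide, whose chelated adduct with MeMgBr resists over-addition; the low temperature should protect the α-alkoxy stereocentre (future C14).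

Step 12
Reactants: 19 (R)-1-(2,2-dimethyl-1,3-dioxolan-4-yl)ethan-1-one
Product: 21 (R)-1-(2,2-dimethyl-1,3-dioxolan-4-yl)ethenyl trifluoromethanesulfonate, via potassium enolate 20 (not isolated)
Conditions: KN(SiMe3)2, THF, −78 °C; then PhNTf2, −78 to 0 °C; aq NH4Cl
Reagents that add atoms: N-phenylbis(trifluoromethanesulfonimide), O=S(=O)(N(c1ccccc1)S(=O)(=O)C(F)(F)F)C(F)(F)F
Why: Kinetic deprotonation should occur at the unhindered methyl group and not at the α-alkoxy methine, so O-triflation gives the 1-substituted vinyl triflate with the stereocentre intact.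

Step 13
Reactants: 16 (4aR,8aR)-1-ethenyl-2,5,5,8a-tetramethyl-3,4,4a,5,6,7,8,8a-octahydronaphthalene; 21 (R)-1-(2,2-dimethyl-1,3-dioxolan-4-yl)ethenyl trifluoromethanesulfonate
Product: 23 (4S)-2,2-dimethyl-4-{4-[(4aR,8aR)-2,5,5,8a-tetramethyl-3,4,4a,5,6,7,8,8a-octahydronaphthalen-1-yl]but-1-en-2-yl}-1,3-dioxolane, via alkylborane 22 (not isolated)
Conditions: 9-BBN, THF, 0 °C to rt; then 21, PdCl2(dppf) (5 mol %), K3PO4 (3 M aq), DMF, 50 °C
Reagents that add atoms: none
Why: 9-BBN should add to the terminal carbon of the vinyl group only (the tetrasubstituted C8=C9 alkene is too hindered), and the primary alkylborane then joins C12 to C13 by B-alkyl Suzuki–Miyaura coupling; no stereocentre is touched.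

Step 14
Reactants: 23 (4S)-2,2-dimethyl-4-{4-[(4aR,8aR)-2,5,5,8a-tetramethyl-3,4,4a,5,6,7,8,8a-octahydronaphthalen-1-yl]but-1-en-2-yl}-1,3-dioxolane
Product: 24 (2S)-3-methylidene-5-[(4aR,8aR)-2,5,5,8a-tetramethyl-3,4,4a,5,6,7,8,8a-octahydronaphthalen-1-yl]pentane-1,2-diol
Conditions: AcOH/H2O (4:1), 40 °C
Reagents that add atoms: none
Why: Mild aqueous acid hydrolyses the isopropylidene acetal and should be too weak to protonate either alkene or to ionise the allylic alcohol.

Step 15
Reactants: 24 (2S)-3-methylidene-5-[(4aR,8aR)-2,5,5,8a-tetramethyl-3,4,4a,5,6,7,8,8a-octahydronaphthalen-1-yl]pentane-1,2-diol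
Product: 25 (2S)-3-methylidene-5-[(4aR,8aR)-2,5,5,8a-tetramethyl-3,4,4a,5,6,7,8,8a-octahydronaphthalen-1-yl]pentane-1,2-diyl diacetate (CNP0227767.1)
Conditions: Ac2O, pyridine, DMAP (cat.), CH2Cl2, rt
Reagents that add atoms: acetic anhydride, CC(=O)OC(C)=O
Why: DMAP-catalysed acylation should esterify both hydroxyl groups without touching C14 or the alkenes.

**Compound list**

1 | 2,2,6-trimethylcyclohexan-1-one (racemic) | CC1CCCC(C)(C)C1=O | starting material
2 | lithium 2,6,6-trimethylcyclohex-1-en-1-olate | [Li+].[O-]C1=C(C)CCCC1(C)C | intermediate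
3 | allyl 2,6,6-trimethylcyclohex-1-en-1-yl carbonate | C=CCOC(=O)OC1=C(C)CCCC1(C)C | intermediate
4 | (S)-2-allyl-2,6,6-trimethylcyclohexan-1-one | C=CC[C@]1(C)CCCC(C)(C)C1=O | intermediate
5 | (S)-2,2,6-trimethyl-6-[(E)-prop-1-en-1-yl]cyclohexan-1-one | C/C=C/[C@]1(C)CCCC(C)(C)C1=O | intermediate
6 | 3-methyl-5-[(1S)-1,3,3-trimethyl-2-oxocyclohexyl]-1,2,4-trioxolane (ozonide) | CC1OOC(O1)[C@]1(C)CCCC(C)(C)C1=O | intermediate
7 | (S)-1,3,3-trimethyl-2-oxocyclohexane-1-carbaldehyde | O=C[C@]1(C)CCCC(C)(C)C1=O | intermediate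
8 | (6S)-6-(1-hydroxypropyl)-2,2,6-trimethylcyclohexan-1-one (both carbinol epimers) | CCC(O)[C@]1(C)CCCC(C)(C)C1=O | intermediate
9 | (S)-2,2,6-trimethyl-6-propanoylcyclohexan-1-one | CCC(=O)[C@]1(C)CCCC(C)(C)C1=O | intermediate
10 | lithium enolate of 9 at C8 | [Li+].CC=C([O-])[C@]1(C)CCCC(C)(C)C1=O | intermediate
11 | (6S)-2,2,6-trimethyl-6-[2-methyl-4-(triphenyl-λ5-phosphanylidene)butanoyl]cyclohexan-1-one (ylide) | CC(CC=P(c1ccccc1)(c1ccccc1)c1ccccc1)C(=O)[C@]1(C)CCCC(C)(C)C1=O | intermediate
12 | (8aR)-2,5,5,8a-tetramethyl-3,5,6,7,8,8a-hexahydronaphthalen-1(2H)-one (both C8 epimers) | CC1CC=C2C(C)(C)CCC[C@@]2(C)C1=O | intermediate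
13 | (4aR,8aR)-2,5,5,8a-tetramethyloctahydronaphthalen-1(2H)-one (both C8 epimers) | CC1CC[C@@H]2C(C)(C)CCC[C@@]2(C)C1=O | intermediate
14 | potassium enolate of 13 (C8=C9) | [K+].CC1=C([O-])[C@]2(C)CCCC(C)(C)[C@H]2CC1 | intermediate
15 | (4aR,8aR)-2,5,5,8a-tetramethyl-3,4,4a,5,6,7,8,8a-octahydronaphthalen-1-yl trifluoromethanesulfonate | CC1=C(OS(=O)(=O)C(F)(F)F)[C@]2(C)CCCC(C)(C)[C@H]2CC1 | intermediate
16 | (4aR,8aR)-1-ethenyl-2,5,5,8a-tetramethyl-3,4,4a,5,6,7,8,8a-octahydronaphthalene | C=CC1=C(C)CC[C@@H]2C(C)(C)CCC[C@@]12C | intermediate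
17 | methyl (R)-2,2-dimethyl-1,3-dioxolane-4-carboxylate | COC(=O)[C@H]1COC(C)(C)O1 | starting material
18 | (R)-N-methoxy-N,2,2-trimethyl-1,3-dioxolane-4-carboxamide (Weinreb amide) | CON(C)C(=O)[C@H]1COC(C)(C)O1 | intermediate
19 | (R)-1-(2,2-dimethyl-1,3-dioxolan-4-yl)ethan-1-one | CC(=O)[C@H]1COC(C)(C)O1 | intermediate
20 | potassium 1-[(4R)-2,2-dimethyl-1,3-dioxolan-4-yl]ethen-1-olate | [K+].C=C([O-])[C@H]1COC(C)(C)O1 | intermediate
21 | (R)-1-(2,2-dimethyl-1,3-dioxolan-4-yl)ethenyl trifluoromethanesulfonate | C=C(OS(=O)(=O)C(F)(F)F)[C@H]1COC(C)(C)O1 | intermediate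
22 | 9-{2-[(4aR,8aR)-2,5,5,8a-tetramethyl-3,4,4a,5,6,7,8,8a-octahydronaphthalen-1-yl]ethyl}-9-borabicyclo[3.3.1]nonane | CC1=C(CCB2C3CCCC2CCC3)[C@]2(C)CCCC(C)(C)[C@H]2CC1 | intermediate
23 | (4S)-2,2-dimethyl-4-{4-[(4aR,8aR)-2,5,5,8a-tetramethyl-3,4,4a,5,6,7,8,8a-octahydronaphthalen-1-yl]but-1-en-2-yl}-1,3-dioxolane | C=C(CCC1=C(C)CC[C@@H]2C(C)(C)CCC[C@@]12C)[C@H]1COC(C)(C)O1 | intermediate
24 | (2S)-3-methylidene-5-[(4aR,8aR)-2,5,5,8a-tetramethyl-3,4,4a,5,6,7,8,8a-octahydronaphthalen-1-yl]pentane-1,2-diol | C=C(CCC1=C(C)CC[C@@H]2C(C)(C)CCC[C@@]12C)[C@@H](CO)O | intermediate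
25 | (2S)-3-methylidene-5-[(4aR,8aR)-2,5,5,8a-tetramethyl-3,4,4a,5,6,7,8,8a-octahydronaphthalen-1-yl]pentane-1,2-diyl diacetate; labdane numbering 5R,10R,14S | C=C(CCC1=C(C)CC[C@@H]2C(C)(C)CCC[C@@]12C)[C@@H](COC(C)=O)OC(C)=O | target

**Step count**

Total steps: 15. Longest linear sequence: 13 (steps 1–10 and 13–15); steps 11 and 12 form the side-chain branch.

**Steps most likely to fail**

Step 7. The C6 ylide may fail to engage the C5 carbonyl, which lies between two quaternary carbons, or the enolate may add through oxygen; either would leave open-chain material. The fallback sets out from 9 and builds the bridge stepwise. The C8 enolate (LiN(SiMe3)2) is alkylated with allyl bromide to give the allylated diketone F1. Ozonolysis (O3, then Me2S) gives the keto aldehyde F2. A reductive carbonyl coupling under high dilution (McMurry reaction, TiCl3(DME)1.5, Zn–Cu couple, DME, reflux) then joins the C6 aldehyde carbon to the C5 ketone carbon as the alkene. This coupling is at its best with hindered carbonyl groups, and it comes back to the route at 12.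

Step 8. Hydrogen uptake at the hindered trisubstituted alkene may be slow, and delivery from the wrong face would give the cis-fused ketone. The fallback replaces surface hydrogenation with a radical hydrogen-atom-transfer hydrogenation (Mn(dpm)3, PhSiH3, t-BuOOH, i-PrOH). It proceeds stepwise through the tertiary C5 radical and should give the thermodynamically preferred trans fusion. It sets out from 12 and comes back at 13 (no new compound, F0).

Step 13. Hydroboration may lose chemoselectivity on the diene, or the coupling may stall. The fallback sets out from 15 and does not pass through 16. Vinylmagnesium bromide is added to commercial (R)-2,2-dimethyl-1,3-dioxolane-4-carbaldehyde to give the allylic alcohol F3 as a mixture of carbinol epimers. Its vinyl group is hydroborated with 9-BBN (2 equiv) and the borane is coupled with 15 (PdCl2(dppf), K3PO4) to give the coupled alcohol F4. Dess–Martin oxidation gives the ketone F5, and Wittig methylenation (Ph3P=CH2, THF, −78 to 0 °C) comes back to the route at 23.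

**Further compounds**

F1 | step 7 | (6S)-2,2,6-trimethyl-6-(2-methylpent-4-enoyl)cyclohexan-1-one | C=CCC(C)C(=O)[C@]1(C)CCCC(C)(C)C1=O
F2 | step 7 | 3-methyl-4-oxo-4-[(1S)-1,3,3-trimethyl-2-oxocyclohexyl]butanal | O=CCC(C)C(=O)[C@]1(C)CCCC(C)(C)C1=O
F0 | step 8 | none | none
F3 | step 13 | 1-[(4R)-2,2-dimethyl-1,3-dioxolan-4-yl]prop-2-en-1-ol | C=CC(O)[C@H]1COC(C)(C)O1
F4 | step 13 | 1-[(4R)-2,2-dimethyl-1,3-dioxolan-4-yl]-3-[(4aR,8aR)-2,5,5,8a-tetramethyl-3,4,4a,5,6,7,8,8a-octahydronaphthalen-1-yl]propan-1-ol | OC(CCC1=C(C)CC[C@@H]2C(C)(C)CCC[C@@]12C)[C@H]1COC(C)(C)O1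
F5 | step 13 | 1-[(4R)-2,2-dimethyl-1,3-dioxolan-4-yl]-3-[(4aR,8aR)-2,5,5,8a-tetramethyl-3,4,4a,5,6,7,8,8a-octahydronaphthalen-1-yl]propan-1-one | O=C(CCC1=C(C)CC[C@@H]2C(C)(C)CCC[C@@]12C)[C@H]1COC(C)(C)O1
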